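**Plan**

- Retrosynthesis: the bond from the guaiacyl ipso carbon to the dioxane carbon C-11 is cut first, giving an aryl trifluoroborate and a 1,4-benzodioxane that carries acetate on C-11. Then the C-11–O-3′ bond (as a lactone) and the C-10–O-4′ bond are cut, giving 3,5,7-tri-O-benzylquercetin and an (R)-glycerate triflate.
- Forward: both flavonol rings come intact from quercetin. The catechol is freed, O-4′ is alkylated, the dioxane ring is closed as a lactone, C-11 is brought to the acetal level, the guaiacyl ring is joined, and the benzyl groups are removed.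
- Enabling feature: C-11 lies between ring oxygen O-3′ and the aryl group. With OAc in place of aryl it ionises to an oxocarbenium ion (C-11=O-3′ cation) inside the benzo-fused 1,4-dioxane ring. Its neighbour C-10, the only other sp3 atom of that ring, carries the CH2OBn arm and screens one face. The guaiacyl ipso carbon is para to oxygen and is transferred from boron.
- Stereochemistry: C-10 (S) comes from methyl (R)-glycidate through one SN2 inversion (step 6). C-11 (S) arises in step 9 by trans addition under control of C-10.

Key step: step 9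

Remark: flavonoid numbering is used; the dioxane carbons are called C-10 (bears CH2O, bound to O-4′) and C-11 (bears the aryl group, bound to O-3′). Quercetin, methyl (R)-glycidate and 4-(benzyloxy)-3-methoxyphenylboronic acid are taken as purchasable.

**Route**

Step 1
Reactants: 1 quercetin
Product: 2 quercetin 3′,4′-diphenylmethylene ketal
Conditions: Ph2CCl2 (1.5 equiv), Ph2O, 175 °C
Reagents that add atoms: dichlorodiphenylmethane ClC(Cl)(c1ccccc1)c1ccccc1
Why: Ketal formation with a gem-dichloride: of the five hydroxyls only the vicinal 3′,4′-pair can close a five-membered 1,3-benzodioxole, so the catechol alone should be masked.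

Step 2
Reactants: 2 quercetin 3′,4′-diphenylmethylene ketal
Product: 3 tri-O-benzyl ketal
Conditions: BnBr (4.5 equiv), K2CO3, Bu4NI (cat.), DMF, 80 °C
Reagents that add atoms: benzyl bromide BrCc1ccccc1
Why: Williamson ether synthesis: 3-OH and 7-OH should benzylate readily and the hydrogen-bonded 5-OH at 80 °C, while the diaryl ketal is inert to base.

Step 3
Reactants: 3 tri-O-benzyl ketal
Product: 4 3,5,7-tri-O-benzylquercetin
Conditions: AcOH–H2O 4:1, reflux
Reagents that add atoms: none
Why: Acid-catalysed ketal hydrolysis: the diphenyl-stabilised oxocarbenium ion forms easily in hot aqueous acetic acid, whereas aryl benzyl ethers should survive.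

Step 4
Reactants: 5 methyl (R)-glycidate
Product: 6 methyl (R)-3-(benzyloxy)-2-hydroxypropanoate
Conditions: BnOH (3 equiv), BF3·OEt2 (10 mol %), CH2Cl2, 0 °C to rt
Reagents that add atoms: benzyl alcohol OCc1ccccc1
Why: Lewis-acid-catalysed epoxide alcoholysis: benzyl alcohol should open the activated glycidate at the unhindered C-3 (attack at C-2 is disfavoured by the adjacent ester), so the C-2 stereocentre is not touched and stays R.

Step 5
Reactants: 6 methyl (R)-3-(benzyloxy)-2-hydroxypropanoate
Product: 7 glycerate triflate
Conditions: Tf2O (1.1 equiv), 2,6-lutidine, CH2Cl2, −78 to −20 °C; used crude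
Reagents that add atoms: triflic anhydride O=S(=O)(OS(=O)(=O)C(F)(F)F)C(F)(F)F
Why: O-Sulfonylation of a secondary alcohol with a hindered pyridine base; the C–O bond is not broken, so the R configuration is retained.

Step 6
Reactants: 4 3,5,7-tri-O-benzylquercetin; 7 glycerate triflate
Product: 9 (S)-benzodioxinone lactone, via hydroxy ester 8 (not isolated)
Conditions: K2CO3 (1.05 equiv), MeCN–THF, 0 °C to rt; then p-TsOH (cat.), toluene, 80 °C, 5 Å MS
Reagents that add atoms: none
Why: Williamson-type SN2 displacement followed by acid-catalysed lactonisation: one equivalent of base should ionise the more acidic 4′-OH (para to the pyranone C-2, a vinylogous acid), whose phenoxide displaces the α-triflate with inversion (R to S at the future C-10), and the free 3′-OH then closes the six-membered aryl lactone with loss of methanol.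

Step 7
Reactants: 9 (S)-benzodioxinone lactone
Product: 11 C-11 acetate (both C-11 epimers), via aluminium hemiacetal 10 (not isolated)
Conditions: DIBAL-H (1.2 equiv), CH2Cl2, −78 °C; then pyridine, DMAP, Ac2O, −78 to 0 °C
Reagents that add atoms: acetic anhydride CC(=O)OC(C)=O
Why: Reductive acetylation of a lactone (DIBAL reduction and in situ O-acylation of the aluminium hemiacetal): the aryl lactone is far more electrophilic than the doubly vinylogous pyranone carbonyl, and trapping at −78 °C should fix C-11 at the acetal level; its configuration is irrelevant because it is ionised in step 9.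

Step 8
Reactants: 12 4-(benzyloxy)-3-methoxyphenylboronic acid
Product: 13 potassium aryltrifluoroborate
Conditions: KHF2 (3 equiv), MeOH–H2O, rt
Reagents that add atoms: potassium hydrogen difluoride [K+].F.[F-]
Why: Standard conversion of a boronic acid into its potassium trifluoroborate salt, which gives a crystalline, weighable aryl donor.

Step 9
Reactants: 11 C-11 acetate (both C-11 epimers); 13 potassium aryltrifluoroborate
Product: 15 penta-O-benzyl-2,3-dehydrosilybin B, via aryldifluoroborane 14 (not isolated)
Conditions: BF3·OEt2 (3 equiv), CH2Cl2–MeCN, −40 to 0 °C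
Reagents that add atoms: none
Why: BF3 abstracts fluoride from 13 to give the Lewis-acidic aryldifluoroborane 14, which ionises the C-11 acetate of 11 to the cyclic oxocarbenium ion (C-11=O-3′ cation) paired with an aryl(acetoxy)borate, and the electron-rich aryl group then migrates from boron to C-11 through its ipso carbon (para to OBn), which fixes the 4-oxy-3-methoxy pattern of the new ring. The closest known reaction type is the BF3-promoted coupling of potassium aryltrifluoroborates with O,O-acetals and 2H-chromene acetals, in effect a Lewis-acid C-aryl glycosylation of an anomeric acetate. No ring is closed here: the dioxane ring was closed beforehand as lactone 9 so that C-11 could enter this step at the acetal level. The new stereocentre C-11 (S) is controlled by C-10: in the nearly flat benzo-fused oxocarbenium ring the CH2OBn arm screens one face, so the aryl group should add anti to it and give the 10,11-trans (diequatorial) product, and because the 4-benzyloxybenzylic C-11–O-3′ bond can re-ionise under BF3, any cis isomer should drain to the same more stable trans isomer. The step needs ipso C-arylation rather than Friedel–Crafts attack elsewhere, exocyclic rather than endocyclic ionisation, and no loss of H-10; these are secured by boron-to-carbon delivery within the ion pair, by acetate being a far better leaving group than the ring aryloxide, and by low temperature in a base-free medium.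

Step 10
Reactants: 15 penta-O-benzyl-2,3-dehydrosilybin B
Product: 16 2,3-dehydrosilybin B
Conditions: H2 (1 atm), 10% Pd/C, THF–MeOH, rt
Reagents that add atoms: none
Why: Catalytic hydrogenolysis of the five benzyl ethers under neutral conditions, which should leave the pyranone double bond and both dioxane stereocentres untouched.

**Compound list**

1 | quercetin, 2-(3,4-dihydroxyphenyl)-3,5,7-trihydroxy-4H-chromen-4-one | O=c1c(O)c(-c2ccc(O)c(O)c2)oc2cc(O)cc(O)c12 | starting material
2 | 2-(2,2-diphenyl-1,3-benzodioxol-5-yl)-3,5,7-trihydroxy-4H-chromen-4-one | O=c1c(O)c(-c2ccc3OC(c4ccccc4)(c4ccccc4)Oc3c2)oc2cc(O)cc(O)c12 | intermediate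
3 | 3,5,7-tris(benzyloxy)-2-(2,2-diphenyl-1,3-benzodioxol-5-yl)-4H-chromen-4-one | O=c1c(OCc2ccccc2)c(-c2ccc3OC(c4ccccc4)(c4ccccc4)Oc3c2)oc2cc(OCc3ccccc3)cc(OCc3ccccc3)c12 | intermediate
4 | 3,5,7-tris(benzyloxy)-2-(3,4-dihydroxyphenyl)-4H-chromen-4-one | O=c1c(OCc2ccccc2)c(-c2ccc(O)c(O)c2)oc2cc(OCc3ccccc3)cc(OCc3ccccc3)c12 | intermediate
5 | methyl (2R)-oxirane-2-carboxylate | COC(=O)[C@H]1CO1 | starting material
6 | methyl (2R)-3-(benzyloxy)-2-hydroxypropanoate | COC(=O)[C@H](O)COCc1ccccc1 | intermediate
7 | methyl (2R)-3-(benzyloxy)-2-[(trifluoromethanesulfonyl)oxy]propanoate | COC(=O)[C@H](OS(=O)(=O)C(F)(F)F)COCc1ccccc1 | intermediate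
8 | methyl (2S)-3-(benzyloxy)-2-{2-hydroxy-4-[3,5,7-tris(benzyloxy)-4-oxo-4H-chromen-2-yl]phenoxy}propanoate (formed in the flask) | COC(=O)[C@@H](Oc1ccc(-c2oc3cc(OCc4ccccc4)cc(OCc4ccccc4)c3c(=O)c2OCc2ccccc2)cc1O)COCc1ccccc1 | intermediate
9 | (3S)-3-[(benzyloxy)methyl]-7-[3,5,7-tris(benzyloxy)-4-oxo-4H-chromen-2-yl]-1,4-benzodioxin-2(3H)-one | O=C1Oc2cc(-c3oc4cc(OCc5ccccc5)cc(OCc5ccccc5)c4c(=O)c3OCc3ccccc3)ccc2O[C@H]1COCc1ccccc1 | intermediate
10 | diisobutylaluminium alkoxide of (3S)-3-[(benzyloxy)methyl]-7-[3,5,7-tris(benzyloxy)-4-oxo-4H-chromen-2-yl]-2,3-dihydro-1,4-benzodioxin-2-ol, both C-2 epimers (formed in the flask) | CC(C)C[Al](CC(C)C)OC1Oc2cc(-c3oc4cc(OCc5ccccc5)cc(OCc5ccccc5)c4c(=O)c3OCc3ccccc3)ccc2O[C@H]1COCc1ccccc1 | intermediate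
11 | (3S)-3-[(benzyloxy)methyl]-7-[3,5,7-tris(benzyloxy)-4-oxo-4H-chromen-2-yl]-2,3-dihydro-1,4-benzodioxin-2-yl acetate, both epimers at the acetal carbon (C-11) | CC(=O)OC1Oc2cc(-c3oc4cc(OCc5ccccc5)cc(OCc5ccccc5)c4c(=O)c3OCc3ccccc3)ccc2O[C@H]1COCc1ccccc1 | intermediate
12 | [4-(benzyloxy)-3-methoxyphenyl]boronic acid | COc1cc(B(O)O)ccc1OCc1ccccc1 | starting material
13 | potassium [4-(benzyloxy)-3-methoxyphenyl]trifluoroborate | COc1cc([B-](F)(F)F)ccc1OCc1ccccc1.[K+] | intermediate
14 | [4-(benzyloxy)-3-methoxyphenyl]difluoroborane (formed in the flask) | COc1cc(B(F)F)ccc1OCc1ccccc1 | intermediate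
15 | 3,5,7-tris(benzyloxy)-2-{(2S,3S)-3-[4-(benzyloxy)-3-methoxyphenyl]-2-[(benzyloxy)methyl]-2,3-dihydro-1,4-benzodioxin-6-yl}-4H-chromen-4-one | COc1cc([C@@H]2Oc3cc(-c4oc5cc(OCc6ccccc6)cc(OCc6ccccc6)c5c(=O)c4OCc4ccccc4)ccc3O[C@H]2COCc2ccccc2)ccc1OCc1ccccc1 | intermediate
16 | 2,3-dehydrosilybin B, 3,5,7-trihydroxy-2-[(2S,3S)-3-(4-hydroxy-3-methoxyphenyl)-2-(hydroxymethyl)-2,3-dihydro-1,4-benzodioxin-6-yl]-4H-chromen-4-one | COc1cc([C@@H]2Oc3cc(-c4oc5cc(O)cc(O)c5c(=O)c4O)ccc3O[C@H]2CO)ccc1O | target

**Count and risks**

Total steps: 10. Longest linear sequence: 7 steps (1, 2, 3, 6, 7, 9, 10); steps 4–5 and step 8 are side branches.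

Steps most likely to fail:

1. Step 9. The oxocarbenium ion may lose H-10 (elimination to the 1,4-benzodioxin, which also erases C-10), aryl transfer may be slower than Friedel–Crafts attack by the benzyloxy-rich flavone ring of a second molecule, or facial selectivity may be poor. Fallback (radical/nickel path in place of the cation): setting out from 11, TMSBr in CH2Cl2 at 0 °C should give the α-bromo ether F1, used crude. It is joined under nickel catalysis (NiCl2·glyme, terpyridine-type ligand, DMA–THF, rt) to the arylzinc chloride F2, made from commercial 1-(benzyloxy)-4-bromo-2-methoxybenzene with Mg, LiCl and ZnCl2 in THF. This Negishi coupling of an α-halo ether is the type used for C-aryl glycosides from glycosyl bromides; the C-11 radical/alkylnickel should be arylated anti to the CH2OBn arm. The fallback returns to the route at 15.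

2. Step 7. The aluminium hemiacetal may collapse to the open hydroxy-aldehyde (the aryloxide is a good leaving group), leading to over-reduction or to acylation on the phenol oxygen instead of the hemiacetal oxygen. Fallback (chelate-stabilised reduction and separate acylation): setting out from 9, ring-opening aminolysis with Me(MeO)NH·HCl and Et3N in CH2Cl2 should give the N-methoxy-N-methylamide F3. DIBAL-H (2.2 equiv, THF, −78 °C) reduces it through a stable chelate, and on work-up the aldehyde closes onto the free 3′-OH to give the lactol F4. Ac2O, pyridine and DMAP then give 11, where the fallback returns to the route.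

3. Step 6. Base may enolise the α-aryloxy ester (erosion of configuration at C-10), or dialkylation and alkylation at O-3′ may compete. Fallback (redox condensation under neutral conditions): setting out from 4 and 6, a Mitsunobu reaction (PPh3, DIAD, THF, 0 °C to rt) lets the betaine deprotonate only the more acidic 4′-OH and gives the same inversion. The hydroxy ester 8 is isolated this time and lactonised as in step 6, returning to the route at 9; no compound outside the list is made (F0).

**Further compounds**

F1 | step 9 | 3,5,7-tris(benzyloxy)-2-{(2S)-2-[(benzyloxy)methyl]-3-bromo-2,3-dihydro-1,4-benzodioxin-6-yl}-4H-chromen-4-one, both C-3 epimers | BrC1Oc2cc(-c3oc4cc(OCc5ccccc5)cc(OCc5ccccc5)c4c(=O)c3OCc3ccccc3)ccc2O[C@H]1COCc1ccccc1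
F2 | step 9 | [4-(benzyloxy)-3-methoxyphenyl]zinc chloride | COc1cc([Zn]Cl)ccc1OCc1ccccc1
F3 | step 7 | (2S)-3-(benzyloxy)-2-{2-hydroxy-4-[3,5,7-tris(benzyloxy)-4-oxo-4H-chromen-2-yl]phenoxy}-N-methoxy-N-methylpropanamide | CON(C)C(=O)[C@@H](Oc1ccc(-c2oc3cc(OCc4ccccc4)cc(OCc4ccccc4)c3c(=O)c2OCc2ccccc2)cc1O)COCc1ccccc1
F4 | step 7 | 3,5,7-tris(benzyloxy)-2-{(2S)-2-[(benzyloxy)methyl]-3-hydroxy-2,3-dihydro-1,4-benzodioxin-6-yl}-4H-chromen-4-one, both C-3 epimers | OC1Oc2cc(-c3oc4cc(OCc5ccccc5)cc(OCc5ccccc5)c4c(=O)c3OCc3ccccc3)ccc2O[C@H]1COCc1ccccc1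
F0 | step 6 | none | none
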